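**Retrosynthetic overview**
- The last bond made is the benzylic C–OAr ether: a Mitsunobu inversion joins the 7-OH of (S)-pinocembrin to the (R)-benzylic alcohol of the bicyclic lactone, each half being built separately.
- Bicyclic lactone: the oxolane ring is closed by an intramolecular oxa-Michael addition of a side-chain hydroxyl to an enoate (Wittig on a lactol); the γ-lactone then closes by lactonization, which fixes the cis ring fusion.
- Lactol: Felkin aldol of (R)-O-TBDPS-mandelaldehyde with the enolate of pyruvaldehyde dimethyl acetal, syn-1,3-reduction, acetal hydrolysis.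
- (S)-Pinocembrin: phloroacetophenone to a chromone (pyranone ring closed by intramolecular conjugate addition–elimination of an enaminone), then Rh-catalysed asymmetric 1,4-addition of PhB(OH)2.
- Ring order: pyranone in the flavanone half; oxolane, then γ-lactone in the lactone half; the halves are joined at the end.

Assumption: a telescoped one-pot sequence counts as one step, and metal-bound species (Li enolate, boron chelate, Al hemiacetal, Rh and phosphonium intermediates) are treated as mechanism and carry no number.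

**Route**

Step 1
Reactants: 1 methyl (2R)-2-hydroxy-2-phenylacetate (methyl (R)-mandelate)
Product: 2 methyl (2R)-2-[(tert-butyldiphenylsilyl)oxy]-2-phenylacetate
Conditions: TBDPSCl, imidazole, DMF, rt
Reagents that add atoms: tert-butyl(chloro)diphenylsilane, CC(C)(C)[Si](Cl)(c1ccccc1)c1ccccc1
Why: Imidazole-promoted silyl ether formation; the benzylic stereocentre (R) comes from the chiral pool, and the bulky non-chelating TBDPS group later enforces Felkin control and survives aqueous acid.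

Step 2
Reactants: 2 methyl (2R)-2-[(tert-butyldiphenylsilyl)oxy]-2-phenylacetate
Product: 3 (2R)-2-[(tert-butyldiphenylsilyl)oxy]-2-phenylacetaldehyde
Conditions: DIBAL-H (1.1 eq), CH2Cl2, −78 °C; MeOH, then aq. Rochelle salt; used crude at once
Reagents that add atoms: none
Why: Partial ester reduction; the α-silyloxy ester gives an aluminium hemiacetal that is stable at −78 °C and collapses to the aldehyde only on work-up, so over-reduction and α-epimerization are avoided.

Step 3
Reactants: 3 (2R)-2-[(tert-butyldiphenylsilyl)oxy]-2-phenylacetaldehyde; 4 1,1-dimethoxypropan-2-one (pyruvaldehyde dimethyl acetal)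
Product: 5 (4S,5R)-5-[(tert-butyldiphenylsilyl)oxy]-4-hydroxy-1,1-dimethoxy-5-phenylpentan-2-one
Conditions: 4, LDA, THF, −78 °C, 30 min; then 3, −78 °C, 20 min; AcOH quench at −78 °C
Reagents that add atoms: none
Why: Aldol addition of the kinetic (CH3-side) lithium enolate to the α-silyloxy aldehyde under polar Felkin–Anh control gives the 4,5-anti adduct, setting the new carbinol centre as S (expected dr about 5:1, minor isomer removed by chromatography).

Step 4
Reactants: 5 (4S,5R)-5-[(tert-butyldiphenylsilyl)oxy]-4-hydroxy-1,1-dimethoxy-5-phenylpentan-2-one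
Product: 6 (2R,4S,5R)-5-[(tert-butyldiphenylsilyl)oxy]-1,1-dimethoxy-5-phenylpentane-2,4-diol
Conditions: Et2BOMe, THF/MeOH 4:1, −78 °C; NaBH4; AcOH, then MeOH co-evaporation (Et2BOMe is returned on methanolysis)
Reagents that add atoms: none
Why: Narasaka–Prasad reduction; external hydride delivery to the six-membered boron chelate of the β-hydroxy ketone gives the 1,3-syn diol, setting the new carbinol centre as R.

Step 5
Reactants: 6 (2R,4S,5R)-5-[(tert-butyldiphenylsilyl)oxy]-1,1-dimethoxy-5-phenylpentane-2,4-diol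
Product: 7 (3R,5S)-5-[(R)-[(tert-butyldiphenylsilyl)oxy](phenyl)methyl]oxolane-2,3-diol (lactol; both anomers)
Conditions: 2 M aq. HCl/THF 1:2, 40 °C
Reagents that add atoms: water, O
Why: Acid-catalysed acetal hydrolysis; the freed α-hydroxy aldehyde is trapped by the 4-hydroxyl as the five-membered lactol, and the TBDPS ether is stable to these conditions.

Step 6
Reactants: 7 (3R,5S)-5-[(R)-[(tert-butyldiphenylsilyl)oxy](phenyl)methyl]oxolane-2,3-diol; 8 ethyl 2-(triphenyl-λ5-phosphanylidene)acetate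
Product: 11 (3aR,5S,6aR)-5-[(R)-[(tert-butyldiphenylsilyl)oxy](phenyl)methyl]hexahydrofuro[3,2-b]furan-2-one, via hydroxy enoate 9 (not isolated), via oxolanyl acetate 10 (not isolated)
Conditions: 8 (1.5 eq), MeCN, 80 °C; then DBU (0.2 eq), rt
Reagents that add atoms: none
Why: Wittig olefination of the lactol's open form gives the dihydroxy enoate, whose 6-OH closes the oxolane by a reversible 5-exo-trig intramolecular oxa-Michael addition; only the epimer with CH2CO2Et cis to the 4-OH can lactonize, so the cis-fused lactone (C3a R) is the thermodynamic sink (any Z-enoate converges through the butenolide).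

Step 7
Reactants: 11 (3aR,5S,6aR)-5-[(R)-[(tert-butyldiphenylsilyl)oxy](phenyl)methyl]hexahydrofuro[3,2-b]furan-2-one
Product: 12 (3aR,5S,6aR)-5-[(R)-hydroxy(phenyl)methyl]hexahydrofuro[3,2-b]furan-2-one
Conditions: TBAF, AcOH (1:1), THF, 0 °C to rt
Reagents that add atoms: none
Why: Fluoride-mediated desilylation, buffered with AcOH so that neither lactone opening nor retro-oxa-Michael equilibration of the bicycle occurs.

Step 8
Reactants: 13 1-(2,4,6-trihydroxyphenyl)ethan-1-one (phloroacetophenone)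
Product: 14 1-[2,4-bis(benzyloxy)-6-hydroxyphenyl]ethan-1-one
Conditions: BnBr (2.1 eq), K2CO3, DMF, rt
Reagents that add atoms: benzyl bromide, BrCc1ccccc1
Why: Williamson etherification; two hydroxyls are benzylated while the last ortho-OH, locked in a hydrogen bond to the acetyl carbonyl, stays free.

Step 9
Reactants: 14 1-[2,4-bis(benzyloxy)-6-hydroxyphenyl]ethan-1-one
Product: 16 5,7-bis(benzyloxy)-4H-chromen-4-one, via enaminone 15 (not isolated)
Conditions: DMF-DMA, toluene, 100 °C; evaporate; conc. HCl, CH2Cl2, 40 °C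
Reagents that add atoms: N,N-dimethylformamide dimethyl acetal, COC(OC)N(C)C
Why: Condensation of the methyl ketone with DMF-DMA gives the enaminone, and acid then drives intramolecular conjugate addition of the phenol with loss of Me2NH (addition–elimination) to close the pyranone ring.

Step 10
Reactants: 16 5,7-bis(benzyloxy)-4H-chromen-4-one; 17 phenylboronic acid
Product: 18 (2S)-5,7-bis(benzyloxy)-2-phenyl-2,3-dihydro-4H-chromen-4-one
Conditions: 17 (3 eq), [Rh(OH)(cod)]2 (2 mol%), (S)-MeO-F12-BIPHEP (4.4 mol%), toluene/H2O 10:1, 30 °C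
Reagents that add atoms: none
Why: Hayashi–Miyaura Rh(I)-catalysed asymmetric 1,4-addition; the atropisomeric bisphosphine selects the enone face and sets C2 as S (the (S)-ligand is expected by analogy with (S)-BINAP and cyclohexenone; the sense is checked by the levorotation of 19).

Step 11
Reactants: 18 (2S)-5,7-bis(benzyloxy)-2-phenyl-2,3-dihydro-4H-chromen-4-one
Product: 19 (2S)-5,7-dihydroxy-2-phenyl-2,3-dihydro-4H-chromen-4-one ((S)-pinocembrin)
Conditions: H2 (1 atm), 10% Pd/C, EtOAc/MeOH, rt, stopped at full debenzylation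
Reagents that add atoms: none
Why: Hydrogenolysis of both benzyl ethers under neutral conditions leaves the ketone and the base-labile C2 centre untouched.

Step 12
Reactants: 12 (3aR,5S,6aR)-5-[(R)-hydroxy(phenyl)methyl]hexahydrofuro[3,2-b]furan-2-one; 19 (2S)-5,7-dihydroxy-2-phenyl-2,3-dihydro-4H-chromen-4-one
Product: 20 (3aR,5S,6aR)-5-[(S)-{[(2S)-5-hydroxy-4-oxo-2-phenyl-3,4-dihydro-2H-chromen-7-yl]oxy}(phenyl)methyl]hexahydrofuro[3,2-b]furan-2-one (CNP0152032.1)
Conditions: PPh3, DIAD (1.5 eq each), THF, 0 °C to rt (DIAD added last)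
Reagents that add atoms: none
Why: Mitsunobu etherification; the acidic, non-chelated 7-OH (the 5-OH is hydrogen-bonded to C4=O) displaces the alkoxyphosphonium by SN2 with inversion at the benzylic carbon (R to S), and the near-neutral conditions spare the flavanone C2 centre and the lactone.

**Compound list**
1 | methyl (2R)-2-hydroxy-2-phenylacetate | COC(=O)[C@H](O)c1ccccc1 | starting material
2 | methyl (2R)-2-[(tert-butyldiphenylsilyl)oxy]-2-phenylacetate | COC(=O)[C@H](O[Si](c1ccccc1)(c1ccccc1)C(C)(C)C)c1ccccc1 | intermediate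
3 | (2R)-2-[(tert-butyldiphenylsilyl)oxy]-2-phenylacetaldehyde | O=C[C@H](O[Si](c1ccccc1)(c1ccccc1)C(C)(C)C)c1ccccc1 | intermediate
4 | 1,1-dimethoxypropan-2-one | CC(=O)C(OC)OC | starting material
5 | (4S,5R)-5-[(tert-butyldiphenylsilyl)oxy]-4-hydroxy-1,1-dimethoxy-5-phenylpentan-2-one | COC(OC)C(=O)C[C@H](O)[C@H](O[Si](c1ccccc1)(c1ccccc1)C(C)(C)C)c1ccccc1 | intermediate
6 | (2R,4S,5R)-5-[(tert-butyldiphenylsilyl)oxy]-1,1-dimethoxy-5-phenylpentane-2,4-diol | COC(OC)[C@H](O)C[C@H](O)[C@H](O[Si](c1ccccc1)(c1ccccc1)C(C)(C)C)c1ccccc1 | intermediate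
7 | (3R,5S)-5-[(R)-[(tert-butyldiphenylsilyl)oxy](phenyl)methyl]oxolane-2,3-diol | OC1O[C@H]([C@H](O[Si](c2ccccc2)(c2ccccc2)C(C)(C)C)c2ccccc2)C[C@H]1O | intermediate
8 | ethyl 2-(triphenyl-λ5-phosphanylidene)acetate | CCOC(=O)C=P(c1ccccc1)(c1ccccc1)c1ccccc1 | starting material
9 | ethyl (2E,4R,6S,7R)-7-[(tert-butyldiphenylsilyl)oxy]-4,6-dihydroxy-7-phenylhept-2-enoate | CCOC(=O)/C=C/[C@H](O)C[C@H](O)[C@H](O[Si](c1ccccc1)(c1ccccc1)C(C)(C)C)c1ccccc1 | intermediate (not isolated)
10 | ethyl 2-[(2R,3R,5S)-5-[(R)-[(tert-butyldiphenylsilyl)oxy](phenyl)methyl]-3-hydroxyoxolan-2-yl]acetate | CCOC(=O)C[C@H]1O[C@H]([C@H](O[Si](c2ccccc2)(c2ccccc2)C(C)(C)C)c2ccccc2)C[C@H]1O | intermediate (not isolated)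
11 | (3aR,5S,6aR)-5-[(R)-[(tert-butyldiphenylsilyl)oxy](phenyl)methyl]hexahydrofuro[3,2-b]furan-2-one | O=C1C[C@H]2O[C@H]([C@H](O[Si](c3ccccc3)(c3ccccc3)C(C)(C)C)c3ccccc3)C[C@H]2O1 | intermediate
12 | (3aR,5S,6aR)-5-[(R)-hydroxy(phenyl)methyl]hexahydrofuro[3,2-b]furan-2-one | O=C1C[C@H]2O[C@H]([C@H](O)c3ccccc3)C[C@H]2O1 | intermediate
13 | 1-(2,4,6-trihydroxyphenyl)ethan-1-one | CC(=O)c1c(O)cc(O)cc1O | starting material
14 | 1-[2,4-bis(benzyloxy)-6-hydroxyphenyl]ethan-1-one | CC(=O)c1c(O)cc(OCc2ccccc2)cc1OCc1ccccc1 | intermediate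
15 | (2E)-1-[2,4-bis(benzyloxy)-6-hydroxyphenyl]-3-(dimethylamino)prop-2-en-1-one | CN(C)/C=C/C(=O)c1c(O)cc(OCc2ccccc2)cc1OCc1ccccc1 | intermediate (not isolated)
16 | 5,7-bis(benzyloxy)-4H-chromen-4-one | O=c1ccoc2cc(OCc3ccccc3)cc(OCc3ccccc3)c12 | intermediate
17 | phenylboronic acid | OB(O)c1ccccc1 | starting material
18 | (2S)-5,7-bis(benzyloxy)-2-phenyl-2,3-dihydro-4H-chromen-4-one | O=C1C[C@@H](c2ccccc2)Oc2cc(OCc3ccccc3)cc(OCc3ccccc3)c12 | intermediate
19 | (2S)-5,7-dihydroxy-2-phenyl-2,3-dihydro-4H-chromen-4-one | O=C1C[C@@H](c2ccccc2)Oc2cc(O)cc(O)c12 | intermediate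
20 | (3aR,5S,6aR)-5-[(S)-{[(2S)-5-hydroxy-4-oxo-2-phenyl-3,4-dihydro-2H-chromen-7-yl]oxy}(phenyl)methyl]hexahydrofuro[3,2-b]furan-2-one | O=C1C[C@H]2O[C@H]([C@@H](Oc3cc(O)c4c(c3)O[C@H](c3ccccc3)CC4=O)c3ccccc3)C[C@H]2O1 | target

**Totals**
Total step count: 12.
Longest linear sequence: 8 steps (steps 1–7, then step 12), which is two thirds of the total; the flavanone branch (steps 8–11) runs in parallel.

**Steps most likely to fail, with fallbacks**

Step 3 (aldol). Aldehyde 3 epimerizes easily and the Felkin ratio of a lithium enolate may be modest. The fallback sets out from 3 and comes back at lactol 7, using pyruvate instead of the acetal as the three-carbon unit. Methyl pyruvate is silylated (TMSCl, Et3N) to methyl 2-[(trimethylsilyl)oxy]prop-2-enoate F1. F1 adds to 3 in a BF3·OEt2-mediated Mukaiyama aldol (CH2Cl2, −78 °C, open transition state, higher Felkin selectivity) to give methyl (4S,5R)-5-[(tert-butyldiphenylsilyl)oxy]-4-hydroxy-2-oxo-5-phenylpentanoate F2. Et2BOMe/NaBH4 reduction gives methyl (2R,4S,5R)-5-[(tert-butyldiphenylsilyl)oxy]-2,4-dihydroxy-5-phenylpentanoate F3. F3 closes with catalytic TsOH to (3R,5S)-3-hydroxy-5-[(R)-[(tert-butyldiphenylsilyl)oxy](phenyl)methyl]oxolan-2-one F4, and DIBAL-H at −78 °C reduces F4 to 7.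

Step 10 (asymmetric 1,4-arylation). 5-Alkoxychromones are sluggish acceptors, and both ee and sense of induction have to be confirmed. The fallback sets out from 14 and comes back at 18. Claisen–Schmidt condensation of 14 with benzaldehyde (KOH, EtOH) gives (2E)-1-[2,4-bis(benzyloxy)-6-hydroxyphenyl]-3-phenylprop-2-en-1-one F5. NaOAc in refluxing EtOH closes the pyranone ring by intramolecular oxa-Michael addition to give racemic 5,7-bis(benzyloxy)-2-phenyl-2,3-dihydro-4H-chromen-4-one F6. Preparative HPLC on a chiral stationary phase separates 18 from (2R)-5,7-bis(benzyloxy)-2-phenyl-2,3-dihydro-4H-chromen-4-one F7, which is racemized with base and recycled.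

Step 12 (Mitsunobu). The alcohol is secondary, benzylic and α-branched, so slow activation, elimination or partial loss of inversion are possible. The fallback sets out from 12 and comes back at 20 by a two-step sulfonate displacement. MsCl/Et3N (CH2Cl2, −20 °C) converts 12 with retention into (R)-[(3aR,5S,6aR)-2-oxohexahydrofuro[3,2-b]furan-5-yl](phenyl)methyl methanesulfonate F8 (the β-oxygen disfavours ionization). The caesium 7-phenoxide of 19 (1 eq Cs2CO3, MeCN, 0 °C to rt) displaces it by SN2 with inversion to give 20; the temperature is kept low to avoid flavanone ring opening.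

**Further compounds**
F1 | step 3 | methyl 2-[(trimethylsilyl)oxy]prop-2-enoate | COC(=O)C(=C)O[Si](C)(C)C
F2 | step 3 | methyl (4S,5R)-5-[(tert-butyldiphenylsilyl)oxy]-4-hydroxy-2-oxo-5-phenylpentanoate | COC(=O)C(=O)C[C@H](O)[C@H](O[Si](c1ccccc1)(c1ccccc1)C(C)(C)C)c1ccccc1
F3 | step 3 | methyl (2R,4S,5R)-5-[(tert-butyldiphenylsilyl)oxy]-2,4-dihydroxy-5-phenylpentanoate | COC(=O)[C@H](O)C[C@H](O)[C@H](O[Si](c1ccccc1)(c1ccccc1)C(C)(C)C)c1ccccc1
F4 | step 3 | (3R,5S)-3-hydroxy-5-[(R)-[(tert-butyldiphenylsilyl)oxy](phenyl)methyl]oxolan-2-one | O=C1O[C@H]([C@H](O[Si](c2ccccc2)(c2ccccc2)C(C)(C)C)c2ccccc2)C[C@H]1O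
F5 | step 10 | (2E)-1-[2,4-bis(benzyloxy)-6-hydroxyphenyl]-3-phenylprop-2-en-1-one | O=C(/C=C/c1ccccc1)c1c(O)cc(OCc2ccccc2)cc1OCc1ccccc1
F6 | step 10 | rac-5,7-bis(benzyloxy)-2-phenyl-2,3-dihydro-4H-chromen-4-one | O=C1CC(c2ccccc2)Oc2cc(OCc3ccccc3)cc(OCc3ccccc3)c12
F7 | step 10 | (2R)-5,7-bis(benzyloxy)-2-phenyl-2,3-dihydro-4H-chromen-4-one | O=C1C[C@H](c2ccccc2)Oc2cc(OCc3ccccc3)cc(OCc3ccccc3)c12
F8 | step 12 | (R)-[(3aR,5S,6aR)-2-oxohexahydrofuro[3,2-b]furan-5-yl](phenyl)methyl methanesulfonate | O=C1C[C@H]2O[C@H]([C@H](OS(C)(=O)=O)c3ccccc3)C[C@H]2O1
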